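**Strategy**

The cis-octalin is disconnected at C4a–C5 as an anionic oxy-Cope retron: the C7 oxygen, the cis C4a/C8a fusion and the ring A alkene C3=C4 make up a δ,ε-unsaturated ketone (C7–C6–C5–C4a–C4=C3). In one operation the [3,3] shift of a 2-vinylbicyclo[2.2.2]oct-5-en-2-olate cleaves the bond between the carbinol carbon and the methylated bridgehead, forms C4a–C5, closes ring B, fixes the cis fusion and releases ring A with its alkene and the C7 ketone. The precursor is a 1,3-dimethyl-2-vinylbicyclo[2.2.2]oct-5-en-2-ol with endo (E)-but-2-en-2-yl and exo CH2OPMB groups on the ethano bridge, built by Diels–Alder reaction of an o-quinol acetate with an (E)-enone.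

Key step: step 9

**Remarks on the chemistry (assumptions)**

- Octalin numbering: C1 dienoic acid, C2 butenyl, C3 methyl, C3=C4, C4a/C8a fusion, C7 sulfate, C8 methyl. The target is (1R,2R,4aS,7R,8S,8aR): H-1, H-4a, H-7, H-8 and H-8a lie on one face, H-2 on the other.
- Bicycle numbering: C1 methylated bridgehead, C2 carbonyl/carbinol carbon, C3 methyl-bearing carbon, C4 bridgehead CH, C5=C6, C7 (on C1), C8 (on C4).
- The o-quinol acetate is racemic; the absolute configuration is secured by resolving the cycloadduct on a chiral phase within step 4. The acetoxy-bearing centre is erased in step 7, so its configuration is immaterial.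
- The C7–O bond of the target is cis to the C8 methyl and to the C8a–C1 bond, so hydride must enter ring B on the face that carries only hydrogens. The olefination is placed before the ketone reduction so that a free C7 hydroxyl never meets the C1 aldehyde (lactol formation, over-oxidation to a lactone).
- The target is isolated and written as the free acid.

**Route**

Step 1
Reactants: 1 2,6-dimethylphenol
Product: 2 6-acetoxy-2,6-dimethylcyclohexa-2,4-dien-1-one (racemic o-quinol acetate)
Conditions: Pb(OAc)4 (1.1 equiv), AcOH, rt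
Reagents that add atoms: lead tetraacetate, CC(=O)O[Pb](OC(C)=O)(OC(C)=O)OC(C)=O
Why: Wessely acetoxylation, in which the aryloxy intermediate of tetravalent lead passes an acetate ligand to the methyl-bearing ortho carbon; the 2,6-dimethyl pattern gives a dienone that dimerises only slowly, and the new quaternary centre is racemic and is removed again in step 7.

Step 2
Reactants: 3 (Z)-but-2-ene-1,4-diol
Product: 4 (Z)-1,4-bis[(4-methoxybenzyl)oxy]but-2-ene
Conditions: NaH, 4-methoxybenzyl chloride, Bu4NI (cat.), DMF, 0 °C → rt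
Reagents that add atoms: 4-methoxybenzyl chloride, COc1ccc(CCl)cc1
Why: Williamson etherification of both primary allylic alkoxides with iodide catalysis; no stereocentre is formed and the alkene is untouched.

Step 3
Reactants: 4 (Z)-1,4-bis[(4-methoxybenzyl)oxy]but-2-ene; 5 pent-1-en-3-one (ethyl vinyl ketone)
Product: 6 (E)-6-[(4-methoxybenzyl)oxy]hex-4-en-3-one
Conditions: second-generation Grubbs catalyst (H2IMes)(PCy3)Cl2Ru=CHPh (3 mol%), 5 (5 equiv), CH2Cl2, 40 °C
Reagents that add atoms: none
Why: Olefin cross-metathesis between an electron-rich internal olefin and an electron-poor vinyl ketone, a pairing that couples selectively and gives the conjugated E enone under thermodynamic control while using both halves of 4.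

Step 4
Reactants: 2 6-acetoxy-2,6-dimethylcyclohexa-2,4-dien-1-one; 6 (E)-6-[(4-methoxybenzyl)oxy]hex-4-en-3-one
Product: 7 3-acetoxy-8-{[(4-methoxybenzyl)oxy]methyl}-1,3-dimethyl-7-propanoylbicyclo[2.2.2]oct-5-en-2-one (propanoyl endo; CH2OPMB exo; single enantiomer)
Conditions: 6 (2.5 equiv), PhMe, 110 °C, sealed tube; then preparative SFC on a chiral stationary phase (amylose tris(3,5-dimethylphenylcarbamate), CO2/MeOH)
Reagents that add atoms: none
Why: Thermal Diels–Alder reaction with the cyclohexa-2,4-dienone as diene: the carbonyl-bearing diene terminus (C2 of 2) bonds to the acyl-bearing carbon of 6 (the orientation usual for 1-acyl dienes), the propanoyl group lies endo and ends syn to the new C5=C6 bridge, the E geometry of 6 places CH2OPMB trans to it (exo) and the dienophile should enter on the acetoxy face, which fixes the relative configuration at C1, C4, C7 and C8; chromatography on the chiral phase then delivers the enantiomer drawn.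

Step 5
Reactants: 7 3-acetoxy-8-{[(4-methoxybenzyl)oxy]methyl}-1,3-dimethyl-7-propanoylbicyclo[2.2.2]oct-5-en-2-one
Product: 9 (Z)-enol triflate of the propanoyl group of 7 [C7–C(OTf)=CH–CH3; OTf cis to CH3], via potassium Z-enolate 8 (not isolated)
Conditions: KN(SiMe3)2 (1.05 equiv), THF, −78 °C; then PhNTf2, −78 → 0 °C
Reagents that add atoms: N-phenylbis(trifluoromethanesulfonimide), FC(F)(F)S(=O)(=O)N(c1ccccc1)S(=O)(=O)C(F)(F)F
Why: Kinetic enolisation and O-triflation: the ring ketone has no α-hydrogen, the C7 methine is shielded and one equivalent of amide at −78 °C leaves the tertiary acetate alone, so only the ethyl CH2 is deprotonated, and allylic strain against the bulky C7 ring carbon puts the enolate methyl cis to oxygen (Z), which fixes the geometry of the later alkene.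

Step 6
Reactants: 9 (Z)-enol triflate of the propanoyl group of 7
Product: 10 3-acetoxy-7-[(E)-but-2-en-2-yl]-8-{[(4-methoxybenzyl)oxy]methyl}-1,3-dimethylbicyclo[2.2.2]oct-5-en-2-one
Conditions: Me2Zn (2 equiv), Pd(PPh3)4 (5 mol%), THF, 0 °C → rt
Reagents that add atoms: dimethylzinc, C[Zn]C
Why: Negishi cross-coupling: oxidative addition of zerovalent palladium into the C–OTf bond, transmetalation and reductive elimination proceed with retention, so the Z triflate gives the E but-2-en-2-yl group, and dimethylzinc leaves the ketone and the acetate untouched.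

Step 7
Reactants: 10 3-acetoxy-7-[(E)-but-2-en-2-yl]-8-{[(4-methoxybenzyl)oxy]methyl}-1,3-dimethylbicyclo[2.2.2]oct-5-en-2-one
Product: 12 7-[(E)-but-2-en-2-yl]-8-{[(4-methoxybenzyl)oxy]methyl}-1,3-dimethylbicyclo[2.2.2]oct-5-en-2-one (C3 methyl syn to the C7–C8 bridge), via samarium enolate 11 (not isolated)
Conditions: SmI2 (2.5 equiv), THF/MeOH, −78 °C; pH 7 buffer
Reagents that add atoms: none
Why: Reductive cleavage of the α-acyloxy ketone by divalent samarium (two single-electron transfers expel acetate) gives enolate 11, which should be protonated at −78 °C from the face of the C5=C6 bridge because the exo CH2OPMB group on C8 covers the other face, so the C3 methyl ends up pointing to the C7–C8 bridge under kinetic control.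

Step 8
Reactants: 12 7-[(E)-but-2-en-2-yl]-8-{[(4-methoxybenzyl)oxy]methyl}-1,3-dimethylbicyclo[2.2.2]oct-5-en-2-one; 13 vinylmagnesium bromide
Product: 14 7-[(E)-but-2-en-2-yl]-8-{[(4-methoxybenzyl)oxy]methyl}-1,3-dimethyl-2-vinylbicyclo[2.2.2]oct-5-en-2-ol (vinyl syn to C5=C6; hydroxyl syn to C7–C8)
Conditions: CeCl3 (anhydrous, 1.5 equiv), THF, −78 °C; then H2O
Reagents that add atoms: none
Why: Grignard 1,2-addition promoted by CeCl3, which suppresses enolisation of the hindered, epimerisable ketone; the nucleophile should enter from the face of the C5=C6 bridge, which offers only sp2 C–H and H-3, whereas the other face is blocked by the C3 methyl and the exo hydrogen on C7, so the vinyl group is set syn to the alkene bridge.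

Step 9
Reactants: 14 7-[(E)-but-2-en-2-yl]-8-{[(4-methoxybenzyl)oxy]methyl}-1,3-dimethyl-2-vinylbicyclo[2.2.2]oct-5-en-2-ol
Product: 17 (1R,2R,4aS,8S,8aR)-2-[(E)-but-2-en-2-yl]-1-{[(4-methoxybenzyl)oxy]methyl}-3,8-dimethyl-1,2,4a,5,6,7,8,8a-octahydronaphthalen-7-one (cis-fused; target numbering), via potassium alkoxide 15 (not isolated), via potassium enolate 16 (not isolated)
Conditions: KH (3 equiv), 18-crown-6 (3 equiv), THF, 0 °C → rt; then cannulation into AcOH/THF at −78 °C
Reagents that add atoms: none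
Why: Deprotonation gives the crown-separated alkoxide 15, whose oxyanion weakens the adjacent C1–C2 bond (bicycle numbering) so that the 1,5-diene CH2=CH–C2–C1–C6=C5 undergoes a concerted suprafacial [3,3]-sigmatropic shift near room temperature: C1–C2 breaks, the vinyl terminus bonds to C5 and the enolate 16 (C6=C7–O− in octalin numbering) results. This is the anionic oxy-Cope rearrangement of 2-vinylbicyclo[2.2.2]oct-5-en-2-ols, a known entry to cis-fused octalones. Ring B (C4a–C5–C6–C7–C8–C8a) closes by this single C4a–C5 bond within a boat-like six-centre transition state that the cage enforces, and ring A is released with its C3=C4 alkene. The only new stereocentre, C4a, is fixed by the cage, because the vinyl group can reach C5 only on the face of the carbinol bridge that also carries C8a, so the fusion must be cis, while C1, C2, C8 and C8a are carried over unchanged. The step needs the vinyl group syn to the C5=C6 bridge (step 8), no reaction of the second 1,5-diene through the endo butenyl group (a neutral Cope system, inert at this temperature) and an enolate that does not equilibrate toward C8, which the aprotic medium, the excess of KH and the cold inverse quench secure.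

Step 10
Reactants: 17 (1R,2R,4aS,8S,8aR)-2-[(E)-but-2-en-2-yl]-1-{[(4-methoxybenzyl)oxy]methyl}-3,8-dimethyl-1,2,4a,5,6,7,8,8a-octahydronaphthalen-7-one
Product: 18 (1R,2R,4aS,8S,8aR)-2-[(E)-but-2-en-2-yl]-1-(hydroxymethyl)-3,8-dimethyl-1,2,4a,5,6,7,8,8a-octahydronaphthalen-7-one
Conditions: DDQ (1.3 equiv), CH2Cl2/pH 7 buffer, 0 °C
Reagents that add atoms: none
Why: Oxidative cleavage of the 4-methoxybenzyl ether (hydride abstraction by DDQ, hydrolysis of the oxocarbenium ion) in a neutral buffered medium that leaves the epimerisable C8 centre, the ketone and the two trisubstituted alkenes alone.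

Step 11
Reactants: 18 (1R,2R,4aS,8S,8aR)-2-[(E)-but-2-en-2-yl]-1-(hydroxymethyl)-3,8-dimethyl-1,2,4a,5,6,7,8,8a-octahydronaphthalen-7-one
Product: 19 (1R,2R,4aS,8S,8aR)-2-[(E)-but-2-en-2-yl]-3,8-dimethyl-7-oxo-1,2,4a,5,6,7,8,8a-octahydronaphthalene-1-carbaldehyde
Conditions: Dess–Martin periodinane (1.3 equiv), pyridine, CH2Cl2, 0 °C → rt
Reagents that add atoms: none
Why: Dess–Martin oxidation of the primary alcohol stops at the aldehyde under buffered, non-enolising conditions, so the α-centres C1 and C8 keep their configuration.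

Step 12
Reactants: 19 (1R,2R,4aS,8S,8aR)-2-[(E)-but-2-en-2-yl]-3,8-dimethyl-7-oxo-1,2,4a,5,6,7,8,8a-octahydronaphthalene-1-carbaldehyde; 20 triethyl 4-phosphonocrotonate
Product: 21 ethyl (2E,4E)-5-[(1R,2R,4aS,8S,8aR)-2-[(E)-but-2-en-2-yl]-3,8-dimethyl-7-oxo-1,2,4a,5,6,7,8,8a-octahydronaphthalen-1-yl]penta-2,4-dienoate
Conditions: 20 (1.5 equiv), LiN(SiMe3)2 (1.3 equiv), THF, −78 °C; then 19, −78 → 0 °C
Reagents that add atoms: none
Why: Vinylogous Horner–Wadsworth–Emmons olefination: the stabilised lithium phosphonate (kept in excess over the amide base) attacks only the aldehyde, being too weak a base to enolise the flanked ketone, and reversible addition followed by elimination should give the new double bond E while the E crotonate unit is retained.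

Step 13
Reactants: 21 ethyl (2E,4E)-5-[(1R,2R,4aS,8S,8aR)-2-[(E)-but-2-en-2-yl]-3,8-dimethyl-7-oxo-1,2,4a,5,6,7,8,8a-octahydronaphthalen-1-yl]penta-2,4-dienoate
Product: 22 ethyl (2E,4E)-5-[(1R,2R,4aS,7R,8S,8aR)-2-[(E)-but-2-en-2-yl]-7-hydroxy-3,8-dimethyl-1,2,4a,5,6,7,8,8a-octahydronaphthalen-1-yl]penta-2,4-dienoate
Conditions: NaBH4, CeCl3·7H2O, MeOH, −40 °C
Reagents that add atoms: none
Why: Luche reduction, chemoselective for the ketone over the dienoate and non-basic toward C8: hydride should add along the axial trajectory on the ring B face that carries only hydrogens, anti to the flanking C8 methyl and to the C8a–C1 and C4a–C4 bonds, so the C7 hydroxyl forms cis to the C8 methyl (7R).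

Step 14
Reactants: 22 ethyl (2E,4E)-5-[(1R,2R,4aS,7R,8S,8aR)-2-[(E)-but-2-en-2-yl]-7-hydroxy-3,8-dimethyl-1,2,4a,5,6,7,8,8a-octahydronaphthalen-1-yl]penta-2,4-dienoate
Product: 23 pyridinium salt of the C7 sulfate monoester of 22
Conditions: SO3·pyridine (5 equiv), pyridine, rt → 40 °C
Reagents that add atoms: sulfur trioxide–pyridine complex, [O-]S(=O)(=O)[n+]1ccccc1
Why: O-Sulfation of the secondary alcohol by the sulfur trioxide–amine complex takes place at oxygen with retention at C7 and gives the stable pyridinium sulfate monoester, the ester and the alkenes being inert.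

Step 15
Reactants: 23 pyridinium salt of the C7 sulfate monoester of 22
Product: 25 (2E,4E)-5-[(1R,2R,4aS,7R,8S,8aR)-2-[(E)-but-2-en-2-yl]-3,8-dimethyl-7-(sulfooxy)-1,2,4a,5,6,7,8,8a-octahydronaphthalen-1-yl]penta-2,4-dienoic acid (target), via dilithium salt 24 (not isolated)
Conditions: LiOH, THF/MeOH/H2O, rt; then dilute HCl to pH 2 at 0 °C, C18 reverse-phase desalting, lyophilisation
Reagents that add atoms: lithium hydroxide, [Li+].[OH-]
Why: Saponification of the ethyl dienoate by acyl–oxygen cleavage; the anionic sulfate monoester resists hydroxide, and brief cold acidification should liberate the free acid without solvolysis of the secondary sulfate.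

**Compound list**

1 | 2,6-dimethylphenol | Cc1cccc(C)c1O | starting material
2 | 6-acetoxy-2,6-dimethylcyclohexa-2,4-dien-1-one (racemic) | CC(=O)OC1(C)C=CC=C(C)C1=O | intermediate
3 | (Z)-but-2-ene-1,4-diol | OC/C=C\CO | starting material
4 | (Z)-1,4-bis[(4-methoxybenzyl)oxy]but-2-ene | COc1ccc(COC/C=C\COCc2ccc(OC)cc2)cc1 | intermediate
5 | pent-1-en-3-one | CCC(=O)C=C | starting material
6 | (E)-6-[(4-methoxybenzyl)oxy]hex-4-en-3-one | CCC(=O)/C=C/COCc1ccc(OC)cc1 | intermediate
7 | 3-acetoxy-8-{[(4-methoxybenzyl)oxy]methyl}-1,3-dimethyl-7-propanoylbicyclo[2.2.2]oct-5-en-2-one; propanoyl syn to C5=C6, CH2OPMB syn to the C2–C3 bridge, acetoxy syn to the C7–C8 bridge; single enantiomer after resolution | CCC(=O)[C@@H]1[C@]2(C)C=C[C@H]([C@H]1COCc3ccc(OC)cc3)[C@](C)(OC(C)=O)C2=O | intermediate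
8 | potassium (Z)-enolate of the propanoyl group of 7 | C/C=C(\[O-])[C@@H]1[C@]2(C)C=C[C@H]([C@H]1COCc3ccc(OC)cc3)[C@](C)(OC(C)=O)C2=O.[K+] | intermediate (not isolated)
9 | (Z)-enol triflate of 7 [C7–C(OTf)=CH–CH3, OTf cis to CH3] | C/C=C(\OS(=O)(=O)C(F)(F)F)[C@@H]1[C@]2(C)C=C[C@H]([C@H]1COCc3ccc(OC)cc3)[C@](C)(OC(C)=O)C2=O | intermediate
10 | 3-acetoxy-7-[(E)-but-2-en-2-yl]-8-{[(4-methoxybenzyl)oxy]methyl}-1,3-dimethylbicyclo[2.2.2]oct-5-en-2-one | C/C=C(\C)[C@@H]1[C@]2(C)C=C[C@H]([C@H]1COCc3ccc(OC)cc3)[C@](C)(OC(C)=O)C2=O | intermediate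
11 | diiodosamarium enolate (C2=C3, C2–O–SmI2) derived from 10 | C/C=C(\C)[C@@H]1[C@]2(C)C=C[C@H]([C@H]1COCc3ccc(OC)cc3)C(C)=C2O[Sm](I)I | intermediate (not isolated)
12 | 7-[(E)-but-2-en-2-yl]-8-{[(4-methoxybenzyl)oxy]methyl}-1,3-dimethylbicyclo[2.2.2]oct-5-en-2-one; C3 methyl syn to the C7–C8 bridge, H-3 syn to C5=C6 | C/C=C(\C)[C@@H]1[C@]2(C)C=C[C@H]([C@H]1COCc3ccc(OC)cc3)[C@H](C)C2=O | intermediate
13 | vinylmagnesium bromide | C=C[Mg]Br | starting material
14 | 7-[(E)-but-2-en-2-yl]-8-{[(4-methoxybenzyl)oxy]methyl}-1,3-dimethyl-2-vinylbicyclo[2.2.2]oct-5-en-2-ol; vinyl syn to C5=C6, hydroxyl syn to C7–C8, butenyl endo, CH2OPMB exo | C/C=C(\C)[C@@H]1[C@]2(C)C=C[C@H]([C@H]1COCc3ccc(OC)cc3)[C@H](C)[C@@]2(O)C=C | intermediate (precursor of the key step)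
15 | potassium alkoxide of 14 | C/C=C(\C)[C@@H]1[C@]2(C)C=C[C@H]([C@H]1COCc3ccc(OC)cc3)[C@H](C)[C@@]2([O-])C=C.[K+] | intermediate (not isolated)
16 | potassium enolate (C6=C7–O−) of 17 | C/C=C(\C)[C@@H]1C(C)=C[C@H]2CC=C([O-])[C@@H](C)[C@H]2[C@H]1COCc3ccc(OC)cc3.[K+] | intermediate (not isolated)
17 | (1R,2R,4aS,8S,8aR)-2-[(E)-but-2-en-2-yl]-1-{[(4-methoxybenzyl)oxy]methyl}-3,8-dimethyl-1,2,4a,5,6,7,8,8a-octahydronaphthalen-7-one, cis-fused (target numbering) | C/C=C(\C)[C@@H]1C(C)=C[C@H]2CCC(=O)[C@@H](C)[C@H]2[C@H]1COCc3ccc(OC)cc3 | intermediate (product of the key step)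
18 | (1R,2R,4aS,8S,8aR)-2-[(E)-but-2-en-2-yl]-1-(hydroxymethyl)-3,8-dimethyl-1,2,4a,5,6,7,8,8a-octahydronaphthalen-7-one | C/C=C(\C)[C@@H]1C(C)=C[C@H]2CCC(=O)[C@@H](C)[C@H]2[C@H]1CO | intermediate
19 | (1R,2R,4aS,8S,8aR)-2-[(E)-but-2-en-2-yl]-3,8-dimethyl-7-oxo-1,2,4a,5,6,7,8,8a-octahydronaphthalene-1-carbaldehyde | C/C=C(\C)[C@@H]1C(C)=C[C@H]2CCC(=O)[C@@H](C)[C@H]2[C@H]1C=O | intermediate
20 | triethyl 4-phosphonocrotonate [ethyl (E)-4-(diethoxyphosphoryl)but-2-enoate] | CCOC(=O)/C=C/CP(=O)(OCC)OCC | starting material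
21 | ethyl (2E,4E)-5-[(1R,2R,4aS,8S,8aR)-2-[(E)-but-2-en-2-yl]-3,8-dimethyl-7-oxo-1,2,4a,5,6,7,8,8a-octahydronaphthalen-1-yl]penta-2,4-dienoate | C/C=C(\C)[C@@H]1C(C)=C[C@H]2CCC(=O)[C@@H](C)[C@H]2[C@H]1/C=C/C=C/C(=O)OCC | intermediate
22 | ethyl (2E,4E)-5-[(1R,2R,4aS,7R,8S,8aR)-2-[(E)-but-2-en-2-yl]-7-hydroxy-3,8-dimethyl-1,2,4a,5,6,7,8,8a-octahydronaphthalen-1-yl]penta-2,4-dienoate | C/C=C(\C)[C@@H]1C(C)=C[C@H]2CC[C@@H](O)[C@@H](C)[C@H]2[C@H]1/C=C/C=C/C(=O)OCC | intermediate
23 | pyridinium salt of the C7 sulfate monoester of 22 | C/C=C(\C)[C@@H]1C(C)=C[C@H]2CC[C@@H](OS(=O)(=O)[O-])[C@@H](C)[C@H]2[C@H]1/C=C/C=C/C(=O)OCC.c1cc[nH+]cc1 | intermediate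
24 | dilithium salt (carboxylate and sulfate) of 25 | C/C=C(\C)[C@@H]1C(C)=C[C@H]2CC[C@@H](OS(=O)(=O)[O-])[C@@H](C)[C@H]2[C@H]1/C=C/C=C/C(=O)[O-].[Li+].[Li+] | intermediate (not isolated)
25 | (2E,4E)-5-[(1R,2R,4aS,7R,8S,8aR)-2-[(E)-but-2-en-2-yl]-3,8-dimethyl-7-(sulfooxy)-1,2,4a,5,6,7,8,8a-octahydronaphthalen-1-yl]penta-2,4-dienoic acid | C/C=C(\C)[C@@H]1C(C)=C[C@H]2CC[C@@H](OS(=O)(=O)O)[C@@H](C)[C@H]2[C@H]1/C=C/C=C/C(=O)O | target

**Step count**

Total: 15 steps (the chromatographic resolution is part of step 4). Longest linear sequence: 14 steps (3 → 25, steps 2 to 15).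

**Steps most likely to fail, with fallbacks**

Step 4 (cycloaddition). The 1,2-disubstituted enone may add to the 2-methylated dienone more slowly than 2 dimerises or aromatises by acetoxy migration, and a slow reaction at high temperature erodes endo and regiochemical control. The fallback sets out from 4 and 2 and returns at 7; it moves the construction of the ethyl ketone behind the cycloaddition. Cross-metathesis of 4 with crotonaldehyde (same ruthenium catalyst) gives (E)-4-[(4-methoxybenzyl)oxy]but-2-enal F1, a smaller and more electrophilic dienophile whose formyl group is the stronger endo director. Its cycloaddition with 2 under the same orientation rules gives 3-acetoxy-8-{[(4-methoxybenzyl)oxy]methyl}-1,3-dimethyl-2-oxobicyclo[2.2.2]oct-5-ene-7-carbaldehyde F2. EtMgBr at −78 °C adds only to the formyl group (the ring ketone is quaternary on both sides) to give the 7-(1-hydroxypropyl) compound F3 as a carbinol mixture. Dess–Martin oxidation of F3 gives 7, which is resolved as before.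

Step 7 (deacetoxylation and protonation). Protonation of enolate 11 on the wrong face, or epimerisation of the strained α-methyl ketone on work-up, would give the C3 epimer, which would also turn the facial preference of the vinyl addition. The fallback sets out from 12 (any epimer ratio) and returns at 17; it erases the centre and creates the C8 methyl stereocentre on the octalone instead. LiN(SiMe3)2/Me3SiCl converts 12 into the trimethylsilyl enol ether F4, and Saegusa–Ito oxidation (Pd(OAc)2, MeCN) gives the exocyclic 3-methylene ketone F5, the only possible direction since a bridgehead alkene is excluded. Vinylmagnesium bromide with CeCl3 adds 1,2 from the now unhindered alkene face to give the 3-methylene-2-vinyl carbinol F6. KH/18-crown-6 rearranges F6 to the 8-methylene cis-octalin-7-one F7. Conjugate reduction of F7 with LiBH(s-Bu)3 at −78 °C and kinetic protonation of the resulting C7–C8 enolate on the hydrogen-only face of ring B should give 17.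

Step 9 (key rearrangement). The potassium alkoxide may cleave heterolytically to an allyl anion and an enone that do not reclose, or the product enolate may exchange protons and scramble C8 before the quench. The fallback sets out from 14 and returns at 17; it replaces the charge-accelerated shift by the neutral thermal variant through silyl derivatives. Silylation (Me3SiOTf, 2,6-lutidine) gives the trimethylsilyl ether F8. Thermolysis in a sealed tube (PhMe, about 200 °C) effects the [3,3] shift to the regiodefined trimethylsilyl enol ether F9; the competing hydrocarbon Cope shift through the hindered trisubstituted butenyl terminus is expected to be slower than the siloxy-substituted one. Bu4NF/AcOH at −78 °C unmasks F9 to 17 without exposing C8 to base.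

**Further compounds**

F1 | step 4 | (E)-4-[(4-methoxybenzyl)oxy]but-2-enal | O=C/C=C/COCc1ccc(OC)cc1
F2 | step 4 | 3-acetoxy-8-{[(4-methoxybenzyl)oxy]methyl}-1,3-dimethyl-2-oxobicyclo[2.2.2]oct-5-ene-7-carbaldehyde (formyl endo; racemic, enantiomer leading to 7 drawn) | O=C[C@@H]1[C@]2(C)C=C[C@H]([C@H]1COCc3ccc(OC)cc3)[C@](C)(OC(C)=O)C2=O
F3 | step 4 | 3-acetoxy-7-(1-hydroxypropyl)-8-{[(4-methoxybenzyl)oxy]methyl}-1,3-dimethylbicyclo[2.2.2]oct-5-en-2-one (carbinol epimers) | CCC(O)[C@@H]1[C@]2(C)C=C[C@H]([C@H]1COCc3ccc(OC)cc3)[C@](C)(OC(C)=O)C2=O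
F4 | step 7 | trimethylsilyl enol ether (C2=C3) of 12 | C/C=C(\C)[C@@H]1[C@]2(C)C=C[C@H]([C@H]1COCc3ccc(OC)cc3)C(C)=C2O[Si](C)(C)C
F5 | step 7 | 7-[(E)-but-2-en-2-yl]-8-{[(4-methoxybenzyl)oxy]methyl}-1-methyl-3-methylenebicyclo[2.2.2]oct-5-en-2-one | C/C=C(\C)[C@@H]1[C@]2(C)C=C[C@H]([C@H]1COCc3ccc(OC)cc3)C(=C)C2=O
F6 | step 7 | 7-[(E)-but-2-en-2-yl]-8-{[(4-methoxybenzyl)oxy]methyl}-1-methyl-3-methylene-2-vinylbicyclo[2.2.2]oct-5-en-2-ol (vinyl syn to C5=C6) | C/C=C(\C)[C@@H]1[C@]2(C)C=C[C@H]([C@H]1COCc3ccc(OC)cc3)C(=C)[C@@]2(O)C=C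
F7 | step 7 | 2-[(E)-but-2-en-2-yl]-1-{[(4-methoxybenzyl)oxy]methyl}-3-methyl-8-methylene-1,2,4a,5,6,7,8,8a-octahydronaphthalen-7-one (cis-fused) | C/C=C(\C)[C@@H]1C(C)=C[C@H]2CCC(=O)C(=C)[C@H]2[C@H]1COCc3ccc(OC)cc3
F8 | step 9 | trimethylsilyl ether of 14 | C/C=C(\C)[C@@H]1[C@]2(C)C=C[C@H]([C@H]1COCc3ccc(OC)cc3)[C@H](C)[C@@]2(O[Si](C)(C)C)C=C
F9 | step 9 | trimethylsilyl enol ether (C6=C7) of 17 | C/C=C(\C)[C@@H]1C(C)=C[C@H]2CC=C(O[Si](C)(C)C)[C@@H](C)[C@H]2[C@H]1COCc3ccc(OC)cc3
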